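**Retrosynthetic overview**
1. The target comes from a hexabenzyl 6,6'-biflavan by a final O-debenzylation. Its C6–C6' bond is a routine late Suzuki union of two 6-bromoflavan-3,4-diols that differ only at C4 (an all-cis half and a 3,4-trans half).
2. Both halves come from one (S)-6-bromoflav-3-ene by divergent C3–O/C4–O bond formation on the aryl face: wet conditions (Woodward) give 3,4-cis, dry conditions (Prévost) give 3,4-trans.
3. The (S)-flavene comes from the key C2–O1 bond: an enantioselective dehydrative 6-endo closure of a 2'-hydroxychalcone-derived allylic alcohol.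
4. The allylic alcohol comes from a chalcone, made from 5-bromo-3,4-di-O-benzylgallacetophenone and 4-(benzyloxy)benzaldehyde.
5. Ring order: rings A and B are bought as arenes, ring C of each half is closed in the C–O step, and the two finished halves are joined at the end.

Assumption: the sense of induction of the chiral acid in step 5 cannot be predicted with certainty; the catalyst enantiomer used is the one that delivers the (S)-flavene.

Compound 7 is divided between steps 6 and 7.

**Step 1**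
Reactants: 1 gallacetophenone [1-(2,3,4-trihydroxyphenyl)ethan-1-one]
Product: 2 1-[3,4-bis(benzyloxy)-2-hydroxyphenyl]ethan-1-one
Conditions: BnBr (2.1 eq), K2CO3 (2.2 eq), acetone, reflux
Reagents that add atoms: benzyl bromide, BrCc1ccccc1
Why: Williamson etherification in which the 2-OH, locked in a hydrogen bond to the acetyl carbonyl, stays free while the 3- and 4-OH are benzylated.

**Step 2**
Reactants: 2 1-[3,4-bis(benzyloxy)-2-hydroxyphenyl]ethan-1-one
Product: 3 1-[3,4-bis(benzyloxy)-5-bromo-2-hydroxyphenyl]ethan-1-one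
Conditions: NBS (1.05 eq), MeCN, 0 °C to rt, dark
Reagents that add atoms: N-bromosuccinimide, O=C1CCC(=O)N1Br
Why: Electrophilic aromatic bromination goes to the only position para to the free phenol and ortho to the 4-benzyloxy group, which becomes C6 of the flavan.

**Step 3**
Reactants: 3 1-[3,4-bis(benzyloxy)-5-bromo-2-hydroxyphenyl]ethan-1-one; 4 4-(benzyloxy)benzaldehyde
Product: 5 (E)-1-[3,4-bis(benzyloxy)-5-bromo-2-hydroxyphenyl]-3-[4-(benzyloxy)phenyl]prop-2-en-1-one
Conditions: KOH (50% aq.), EtOH, rt, 36 h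
Reagents that add atoms: none
Why: Claisen–Schmidt aldol condensation, whose E1cB dehydration gives the (E)-2'-hydroxychalcone.

**Step 4**
Reactants: 5 (E)-1-[3,4-bis(benzyloxy)-5-bromo-2-hydroxyphenyl]-3-[4-(benzyloxy)phenyl]prop-2-en-1-one
Product: 6 racemic (E)-1-[3,4-bis(benzyloxy)-5-bromo-2-hydroxyphenyl]-3-[4-(benzyloxy)phenyl]prop-2-en-1-ol
Conditions: NaBH4 (1.5 eq), CeCl3·7H2O (1.2 eq), MeOH/THF, −20 °C; pH 7 buffer work-up, no chromatography, used at once
Reagents that add atoms: none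
Why: Luche 1,2-reduction of the enone carbonyl gives a racemic carbinol, which is harmless because this stereocentre is erased in the next step.

**Step 5**
Reactants: 6 racemic (E)-1-[3,4-bis(benzyloxy)-5-bromo-2-hydroxyphenyl]-3-[4-(benzyloxy)phenyl]prop-2-en-1-ol
Product: 7 (2S)-7,8-bis(benzyloxy)-2-[4-(benzyloxy)phenyl]-6-bromo-2H-chromene
Conditions: 3,3'-bis(2,4,6-triisopropylphenyl)-1,1'-binaphthyl-2,2'-diyl N-triflylphosphoramide (5 mol%; enantiomer chosen to give (2S)-7), 4 Å MS, toluene, −60 °C, dark; Et3N quench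
Reagents that add atoms: none
Why: Proposed new method: the chiral acid ionises the doubly activated benzylic–allylic carbinol (either enantiomer) to one planar 1,3-diarylallyl cation with quinone-methide character, held as a contact ion pair whose phosphoramide anion also hydrogen-bonds the ring A phenol, and 6-endo attack of that phenol oxygen on the aryl-bearing terminus inside the chiral pocket closes ring C and sets C2 as S in an enantioconvergent way; the closest known reaction type is the chiral N-triflylphosphoramide-catalysed intramolecular asymmetric allylic etherification of phenols through contact ion pairs, together with the racemic acid-induced closure of reduced 2'-hydroxychalcones to flav-3-enes, and enantiocontrol has not been shown on a 4-unsubstituted polyoxygenated flavene.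

**Step 6**
Reactants: 7 (2S)-7,8-bis(benzyloxy)-2-[4-(benzyloxy)phenyl]-6-bromo-2H-chromene
Product: 10 (2R,3R,4R)-7,8-bis(benzyloxy)-2-[4-(benzyloxy)phenyl]-6-bromochromane-3,4-diol, via trans-iodoacetate 8 (not isolated), via cis-hydroxy acetate 9 (not isolated)
Conditions: I2 (1.05 eq), AgOAc (silver acetate, 2.2 eq), AcOH/H2O 25:1, rt then 45 °C, dark; filter, evaporate; K2CO3 (0.3 eq), MeOH, 0 °C
Reagents that add atoms: silver acetate, CC(=O)[O-].[Ag+]
Why: Woodward cis-hydroxylation, in which the iodonium ion forms anti to the 2-aryl group, acetate opens it at benzylic C4, silver-assisted displacement of iodide by the acetate carbonyl inverts C3 to give a cis-fused acetoxonium ion on the aryl face, and water attacks the acetoxonium carbon so that both C–O bonds end up cis to the aryl group (3R,4R) before the acetate is removed by methanolysis.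

**Step 7**
Reactants: 7 (2S)-7,8-bis(benzyloxy)-2-[4-(benzyloxy)phenyl]-6-bromo-2H-chromene
Product: 13 (2R,3R,4S)-7,8-bis(benzyloxy)-2-[4-(benzyloxy)phenyl]-6-bromochromane-3,4-diol, via trans-iodobenzoate 11 (not isolated), via trans-dibenzoate 12 (not isolated)
Conditions: I2 (1.05 eq), PhCO2Ag (silver benzoate, 2.3 eq), 4 Å MS, dry toluene, rt then 60 °C, dark; filter, evaporate; K2CO3 (0.3 eq), MeOH/THF, rt
Reagents that add atoms: silver benzoate, O=C([O-])c1ccccc1.[Ag+]
Why: Prévost reaction, in which the same cis-fused benzoxonium ion forms on the aryl face but, without water, a second benzoate opens it at benzylic C4 with inversion, so the 3-oxygen stays cis to the aryl group and the 4-oxygen ends up trans (3R,4S after methanolysis).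

**Step 8**
Reactants: 13 (2R,3R,4S)-7,8-bis(benzyloxy)-2-[4-(benzyloxy)phenyl]-6-bromochromane-3,4-diol; 10 (2R,3R,4R)-7,8-bis(benzyloxy)-2-[4-(benzyloxy)phenyl]-6-bromochromane-3,4-diol
Product: 15 (2R,2'R,3R,3'R,4R,4'S)-7,7',8,8'-tetrakis(benzyloxy)-2,2'-bis[4-(benzyloxy)phenyl]-[6,6'-bichromane]-3,3',4,4'-tetrol, via pinacol boronate 14 (not isolated)
Conditions: 13, B2pin2 (1.1 eq), KOAc (3 eq), Pd(dppf)Cl2 (5 mol%), 1,4-dioxane, 90 °C; then 10 (0.9 eq), K3PO4 (3 eq), H2O, 80 °C
Reagents that add atoms: none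
Why: Miyaura borylation of the trans-diol bromide followed in the same flask by Suzuki–Miyaura cross-coupling with the cis-diol bromide joins the two C4 epimers through a biaryl with only two ortho substituents, and no stereocentre is touched.

**Step 9**
Reactants: 15 (2R,2'R,3R,3'R,4R,4'S)-7,7',8,8'-tetrakis(benzyloxy)-2,2'-bis[4-(benzyloxy)phenyl]-[6,6'-bichromane]-3,3',4,4'-tetrol
Product: 16 (2R,2'R,3R,3'R,4R,4'S)-2,2'-bis(4-hydroxyphenyl)-[6,6'-bichromane]-3,3',4,4',7,7',8,8'-octol (target)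
Conditions: H2 (1 atm), Pd(OH)2/C, THF/EtOAc, rt; filter under Ar
Reagents that add atoms: none
Why: Hydrogenolysis of the six aryl benzyl ethers under neutral, alcohol-free conditions, under which flavan-3,4-diols are expected to survive (they are classically made by catalytic hydrogenation of dihydroflavonols), so the C4 carbinols should be neither epimerised nor reduced.

**Compound list**
1 | gallacetophenone, 1-(2,3,4-trihydroxyphenyl)ethan-1-one | CC(=O)c1ccc(O)c(O)c1O | starting material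
2 | 1-[3,4-bis(benzyloxy)-2-hydroxyphenyl]ethan-1-one | CC(=O)c1ccc(OCc2ccccc2)c(OCc2ccccc2)c1O | intermediate
3 | 1-[3,4-bis(benzyloxy)-5-bromo-2-hydroxyphenyl]ethan-1-one | CC(=O)c1cc(Br)c(OCc2ccccc2)c(OCc2ccccc2)c1O | intermediate
4 | 4-(benzyloxy)benzaldehyde | O=Cc1ccc(OCc2ccccc2)cc1 | starting material
5 | (E)-1-[3,4-bis(benzyloxy)-5-bromo-2-hydroxyphenyl]-3-[4-(benzyloxy)phenyl]prop-2-en-1-one | O=C(/C=C/c1ccc(OCc2ccccc2)cc1)c1cc(Br)c(OCc2ccccc2)c(OCc2ccccc2)c1O | intermediate
6 | racemic (E)-1-[3,4-bis(benzyloxy)-5-bromo-2-hydroxyphenyl]-3-[4-(benzyloxy)phenyl]prop-2-en-1-ol | OC(/C=C/c1ccc(OCc2ccccc2)cc1)c1cc(Br)c(OCc2ccccc2)c(OCc2ccccc2)c1O | intermediate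
7 | (2S)-7,8-bis(benzyloxy)-2-[4-(benzyloxy)phenyl]-6-bromo-2H-chromene | c1ccccc1COc1ccc([C@H]2Oc3c(cc(Br)c(OCc4ccccc4)c3OCc3ccccc3)C=C2)cc1 | intermediate
8 | (2R,3R,4R)-7,8-bis(benzyloxy)-2-[4-(benzyloxy)phenyl]-6-bromo-3-iodochroman-4-yl acetate (2,3-trans-3,4-trans) | c1ccccc1COc1ccc([C@H]2Oc3c(cc(Br)c(OCc4ccccc4)c3OCc3ccccc3)[C@@H](OC(C)=O)[C@@H]2I)cc1 | intermediate (not isolated)
9 | (2R,3R,4R)-7,8-bis(benzyloxy)-2-[4-(benzyloxy)phenyl]-6-bromo-4-hydroxychroman-3-yl acetate (all-cis; any 4-acetate regioisomer gives the same diol) | c1ccccc1COc1ccc([C@H]2Oc3c(cc(Br)c(OCc4ccccc4)c3OCc3ccccc3)[C@@H](O)[C@H]2OC(C)=O)cc1 | intermediate (not isolated)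
10 | (2R,3R,4R)-7,8-bis(benzyloxy)-2-[4-(benzyloxy)phenyl]-6-bromochromane-3,4-diol (2,3-cis-3,4-cis) | c1ccccc1COc1ccc([C@H]2Oc3c(cc(Br)c(OCc4ccccc4)c3OCc3ccccc3)[C@@H](O)[C@H]2O)cc1 | intermediate
11 | (2R,3R,4R)-7,8-bis(benzyloxy)-2-[4-(benzyloxy)phenyl]-6-bromo-3-iodochroman-4-yl benzoate (2,3-trans-3,4-trans) | c1ccccc1COc1ccc([C@H]2Oc3c(cc(Br)c(OCc4ccccc4)c3OCc3ccccc3)[C@@H](OC(=O)c3ccccc3)[C@@H]2I)cc1 | intermediate (not isolated)
12 | (2R,3S,4S)-7,8-bis(benzyloxy)-2-[4-(benzyloxy)phenyl]-6-bromochromane-3,4-diyl dibenzoate (2,3-cis-3,4-trans) | c1ccccc1COc1ccc([C@H]2Oc3c(cc(Br)c(OCc4ccccc4)c3OCc3ccccc3)[C@H](OC(=O)c3ccccc3)[C@H]2OC(=O)c2ccccc2)cc1 | intermediate (not isolated)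
13 | (2R,3R,4S)-7,8-bis(benzyloxy)-2-[4-(benzyloxy)phenyl]-6-bromochromane-3,4-diol (2,3-cis-3,4-trans) | c1ccccc1COc1ccc([C@H]2Oc3c(cc(Br)c(OCc4ccccc4)c3OCc3ccccc3)[C@H](O)[C@H]2O)cc1 | intermediate
14 | (2R,3R,4S)-7,8-bis(benzyloxy)-2-[4-(benzyloxy)phenyl]-6-(4,4,5,5-tetramethyl-1,3,2-dioxaborolan-2-yl)chromane-3,4-diol | c1ccccc1COc1ccc([C@H]2Oc3c(cc(B4OC(C)(C)C(C)(C)O4)c(OCc4ccccc4)c3OCc3ccccc3)[C@H](O)[C@H]2O)cc1 | intermediate (not isolated)
15 | (2R,2'R,3R,3'R,4R,4'S)-7,7',8,8'-tetrakis(benzyloxy)-2,2'-bis[4-(benzyloxy)phenyl]-[6,6'-bichromane]-3,3',4,4'-tetrol | c1ccccc1COc1ccc([C@H]2Oc3c(cc(-c4cc5c(c(OCc6ccccc6)c4OCc4ccccc4)O[C@H](c4ccc(OCc6ccccc6)cc4)[C@H](O)[C@H]5O)c(OCc4ccccc4)c3OCc3ccccc3)[C@@H](O)[C@H]2O)cc1 | intermediate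
16 | (2R,2'R,3R,3'R,4R,4'S)-2,2'-bis(4-hydroxyphenyl)-[6,6'-bichromane]-3,3',4,4',7,7',8,8'-octol | Oc1ccc([C@H]2Oc3c(cc(-c4cc5c(c(O)c4O)O[C@H](c4ccc(O)cc4)[C@H](O)[C@H]5O)c(O)c3O)[C@@H](O)[C@H]2O)cc1 | target

**Step count and risks**
Total steps: 9 (steps 6 and 7 are parallel branches from 7). Longest linear sequence: 8 (steps 1 to 5, then 6 or 7, then 8 and 9).

The three steps most likely to fail:

Step 5 (the proposed new cyclisation). The carbinol 6 ionises so easily that uncatalysed racemic closure may compete, and the strong acid may re-open the C2–O1 bond of the product, so the enantiomeric excess may be low. The fallback uses known chemistry and sets out from 6: closure with catalytic PPTS in CH2Cl2 gives the racemic 7,8-bis(benzyloxy)-2-[4-(benzyloxy)phenyl]-6-bromo-2H-chromene F1, which is resolved by preparative chiral SFC on an amylose carbamate phase; the (R)-enantiomer is re-equilibrated with catalytic TsOH and resolved again. It comes back to the route at 7.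

Step 6 (Woodward cis-hydroxylation). The benzylic C4 cation is strongly stabilised, so water may add at C4 of the opened ion instead of at the acetoxonium carbon and give the 3,4-trans diol; excess reagent may also iodinate the 4-benzyloxyphenyl ring. The fallback sets out from 13, the trans-diol that step 7 delivers: MnO2 in CH2Cl2 oxidises only the activated benzylic 4-OH to (2R,3S)-7,8-bis(benzyloxy)-2-[4-(benzyloxy)phenyl]-6-bromo-3-hydroxychroman-4-one F2, and NaBH4 in MeOH/THF at −40 °C then delivers hydride anti to the axial 3-OH to give the 3,4-cis diol. It comes back to the route at 10.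

Step 9 (final hydrogenolysis). The two C4 carbinols are electron-rich benzylic alcohols and could be hydrogenolysed or epimerised on palladium, and the product is air- and acid-sensitive. The fallback sets out from 15: TBSOTf and 2,6-lutidine in CH2Cl2 at −40 °C mask the four secondary alcohols as the tetrakis(tert-butyldimethylsilyl) ether of 15 F3, hydrogenolysis (H2, Pd(OH)2/C, EtOAc) gives the tetrakis-O-TBS hexaphenol F4 with the benzylic oxygens protected against C–O cleavage, and HF·pyridine buffered with excess pyridine in THF at 0 °C removes the silyl groups. It comes back to the route at 16.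

**Further compounds**
F1 | step 5 | racemic 7,8-bis(benzyloxy)-2-[4-(benzyloxy)phenyl]-6-bromo-2H-chromene | c1ccccc1COc1ccc(C2Oc3c(cc(Br)c(OCc4ccccc4)c3OCc3ccccc3)C=C2)cc1
F2 | step 6 | (2R,3S)-7,8-bis(benzyloxy)-2-[4-(benzyloxy)phenyl]-6-bromo-3-hydroxychroman-4-one (2,3-cis) | c1ccccc1COc1ccc([C@H]2Oc3c(cc(Br)c(OCc4ccccc4)c3OCc3ccccc3)C(=O)[C@H]2O)cc1
F3 | step 9 | 3,3',4,4'-tetrakis-O-(tert-butyldimethylsilyl) ether of 15 | c1ccccc1COc1ccc([C@H]2Oc3c(cc(-c4cc5c(c(OCc6ccccc6)c4OCc4ccccc4)O[C@H](c4ccc(OCc6ccccc6)cc4)[C@H](O[Si](C)(C)C(C)(C)C)[C@H]5O[Si](C)(C)C(C)(C)C)c(OCc4ccccc4)c3OCc3ccccc3)[C@@H](O[Si](C)(C)C(C)(C)C)[C@H]2O[Si](C)(C)C(C)(C)C)cc1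
F4 | step 9 | 3,3',4,4'-tetrakis-O-(tert-butyldimethylsilyl) ether of 16 | Oc1ccc([C@H]2Oc3c(cc(-c4cc5c(c(O)c4O)O[C@H](c4ccc(O)cc4)[C@H](O[Si](C)(C)C(C)(C)C)[C@H]5O[Si](C)(C)C(C)(C)C)c(O)c3O)[C@@H](O[Si](C)(C)C(C)(C)C)[C@H]2O[Si](C)(C)C(C)(C)C)cc1
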